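Abietane numbering is used (ring A: C1–C5, C10; ring B: C5–C10; ring C: C8, C9, C11–C14). The bridging δ-lactone holds C20 (on C10) and the carbonyl-bearing C4 (on C5) cis across the A/B fusion bond, a 1,5-dioxygen pattern that is the retron of a de Mayo sequence. One intramolecular crossed [2+2] photocycloaddition of a 1,3-dioxin-4-one with a ring B styrene-type alkene therefore makes C20–C10 and C4–C5 together, closing ring A and a temporary cyclobutane that is later opened by retro-aldol. The precursor is a 3,4-dihydronaphthalene tethered by three carbons to a menthone-derived dioxinone, whose ketal fixes the absolute configuration.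

Key step: step 10

Remark on descriptors: C18 = methyl on C4, C19 = lactone carbonyl on C4, C20 = OCH2 on C10; β is the face of the A/B system that carries C20, α the opposite face. The target has H-5 α, C20 β, C19 β, C18 α.

Assumption: the tethered alkene adds to the dioxinone face opposite the isopropyl-bearing carbon of the menthane ring; if the other face reacts, the other spiro epimer from step 8 is carried forward instead.

Step 1
Reactants: 1 1,2,4-trimethoxybenzene
Product: 2 2-(2,3,6-trimethoxyphenyl)propan-2-ol
Conditions: n-BuLi, THF, 0 °C; acetone, −78 °C to rt; H2O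
Reagents that add atoms: acetone, CC(C)=O
Why: Directed ortho-lithiation removes the proton flanked by two methoxy groups and the aryllithium should add to acetone (1,2-addition).

Step 2
Reactants: 2 2-(2,3,6-trimethoxyphenyl)propan-2-ol
Product: 3 1,2,4-trimethoxy-3-(propan-2-yl)benzene
Conditions: Et3SiH, CF3CO2H, CH2Cl2, 0 °C to rt
Reagents that add atoms: none
Why: Ionic hydrogenation: the tertiary benzylic alcohol ionises in acid and Et3SiH should deliver hydride to the cation.

Step 3
Reactants: 3 1,2,4-trimethoxy-3-(propan-2-yl)benzene; 4 succinic anhydride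
Product: 5 4-oxo-4-[2,4,5-trimethoxy-3-(propan-2-yl)phenyl]butanoic acid
Conditions: AlCl3, CH2Cl2/MeNO2, 0 °C; aq. HCl
Reagents that add atoms: none
Why: Friedel–Crafts acylation should take the free position that is ortho to the unhindered 4-methoxy group and para to the 2-methoxy group.

Step 4
Reactants: 5 4-oxo-4-[2,4,5-trimethoxy-3-(propan-2-yl)phenyl]butanoic acid
Product: 6 4-[2,4,5-trimethoxy-3-(propan-2-yl)phenyl]butanoic acid
Conditions: H2 (3 atm), 10% Pd/C, AcOH, HClO4 (cat.), 50 °C
Reagents that add atoms: none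
Why: Catalytic hydrogenolysis of an electron-rich aryl ketone to the methylene under acid.

Step 5
Reactants: 6 4-[2,4,5-trimethoxy-3-(propan-2-yl)phenyl]butanoic acid
Product: 7 5,7,8-trimethoxy-6-(propan-2-yl)-3,4-dihydronaphthalen-1(2H)-one
Conditions: (CF3CO)2O, CF3CO2H, CH2Cl2, 0 °C to rt
Reagents that add atoms: none
Why: Intramolecular Friedel–Crafts acylation through the mixed anhydride at the only free ring position.

Step 6
Reactants: 7 5,7,8-trimethoxy-6-(propan-2-yl)-3,4-dihydronaphthalen-1(2H)-one
Product: 8 5,7,8-trimethoxy-6-(propan-2-yl)-3,4-dihydronaphthalen-1-yl trifluoromethanesulfonate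
Conditions: KN(SiMe3)2, THF, −78 °C; PhNTf2, −78 to 0 °C
Reagents that add atoms: N-phenylbis(trifluoromethanesulfonimide), O=S(=O)(N(c1ccccc1)S(=O)(=O)C(F)(F)F)C(F)(F)F
Why: Enolate O-sulfonylation: deprotonation at the only α-CH2 and trapping with PhNTf2 should give the enol triflate.

Step 7
Reactants: 9 tert-butyl pent-4-enoate
Product: 10 tert-butyl 2-formylpent-4-enoate (racemic, largely enolised)
Conditions: LiN(iPr)2, THF, −78 °C; HCO2Et, −78 to 0 °C; aq. HCl
Reagents that add atoms: ethyl formate, CCOC=O
Why: Crossed Claisen condensation (α-formylation) of the ester lithium enolate with ethyl formate.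

Step 8
Reactants: 10 tert-butyl 2-formylpent-4-enoate; 11 (−)-menthone
Product: 12 spiro ketal of 5-allyl-4H-1,3-dioxin-4-one with (−)-menthone (spiro epimer shown)
Conditions: (CF3CO)2O, CF3CO2H, 0 °C to rt; chromatography
Reagents that add atoms: none
Why: Acid-promoted loss of isobutene and ketalisation of the resulting β-formyl acid (enol form) with the ketone, driven by the anhydride, is the standard dioxinone synthesis; both spiro epimers should form and the one shown is separated.

Step 9
Reactants: 12 spiro ketal of 5-allyl-4H-1,3-dioxin-4-one with (−)-menthone; 8 5,7,8-trimethoxy-6-(propan-2-yl)-3,4-dihydronaphthalen-1-yl trifluoromethanesulfonate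
Product: 14 dioxinone tethered through C3–C2–C1 to C10 of the dihydronaphthalene, via alkylborane 13 (not isolated)
Conditions: 9-BBN, THF, rt; then 8, Pd(dppf)Cl2 (5 mol%), K3PO4, DMF/H2O, 50 °C
Reagents that add atoms: none
Why: Hydroboration places boron on the terminal carbon and the B-alkyl Suzuki–Miyaura coupling with the enol triflate should join C1 to C10 without touching the dioxinone.

Step 10
Reactants: 14 dioxinone tethered through C3–C2–C1 to C10 of the dihydronaphthalene
Product: 15 crossed [2+2] photoadduct (cyclobutane C4–C5–C10–C20, ring A closed)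
Conditions: hν (Pyrex, λ > 290 nm), MeCN/acetone 9:1, 0 °C, 5 mM
Reagents that add atoms: none
Why: Acetone-sensitised excitation gives the dioxinone triplet, whose α-carbon (C4) bonds to C5 through a six-membered transition state, leaving a tertiary benzylic radical at C10 and an α-oxy radical at C20 that collapse to the C20–C10 bond, completing a crossed [2+2] photocycloaddition. The closest known reaction type is the intramolecular dioxinone–alkene photocycloaddition that forms the first half of a de Mayo reaction. Ring A closes in the six-membered (6-endo) radical mode and the cyclobutane by 1,4-biradical recombination. The three-carbon tether allows only a cis-fused cyclobutane on ring B, so C20 and C4 end on one face of the C5–C10 bond and H-5 is trans to C20; the absolute sense follows from the menthone ketal, whose isopropyl-bearing carbon blocks one dioxinone face (the centres at C4 and C20 are temporary). The step needs crossed rather than straight (C4–C10 and C20–C5) closure, which the aryl-bearing, fully substituted C10 should secure by stabilising the benzylic biradical and by disfavouring a bond between two fully substituted carbons.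

Step 11
Reactants: 15 crossed [2+2] photoadduct
Product: 17 methyl ester with 10β-CH(OMe)2 and H-5 α (both C4 epimers), via aldehyde ester 16 (not isolated)
Conditions: NaOMe (0.2 equiv), MeOH, 0 °C; then TsOH (0.4 equiv), HC(OMe)3, rt
Reagents that add atoms: methanol, CO; trimethyl orthoformate, COC(OC)OC
Why: Retro-aldol fragmentation (second half of the de Mayo reaction): methoxide opens the acyl ketal and releases menthone, the cyclobutanolate breaks the C4–C20 bond to an ester enolate and the C20 aldehyde, which is then protected as its dimethyl acetal; C5 and C10 are untouched.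

Step 12
Reactants: 17 methyl ester with 10β-CH(OMe)2 (both C4 epimers)
Product: 18 methyl 11,12,14,20,20-pentamethoxyabieta-8,11,13-trien-19-oate
Conditions: LiN(iPr)2, THF, −78 °C; MeI, DMPU, −78 to −20 °C
Reagents that add atoms: iodomethane, CI
Why: Ester enolate alkylation: MeI should approach from the α face, opposite the axial dimethoxymethyl group on C10, which sets C4 with methyl α and the ester β.

Step 13
Reactants: 18 methyl 11,12,14,20,20-pentamethoxyabieta-8,11,13-trien-19-oate
Product: 21 11,12,14-trimethoxyabieta-8,11,13-trien-19,20-olide, via aldehyde ester 19 (not isolated), via hydroxy ester 20 (not isolated)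
Conditions: 2 M HCl, THF, 40 °C; then NaBH4, MeOH, 0 °C; then TsOH (cat.), PhMe, 80 °C
Reagents that add atoms: water, O
Why: Acetal hydrolysis, NaBH4 reduction of the aldehyde and acid-catalysed lactonisation (transesterification) of the 1,3-diaxial CH2OH and CO2Me groups should close the bridged δ-lactone.

Step 14
Reactants: 21 11,12,14-trimethoxyabieta-8,11,13-trien-19,20-olide
Product: 22 11,12,14-trimethoxyabieta-6,8,11,13-tetraen-19,20-olide
Conditions: DDQ, 1,4-dioxane, 80 °C
Reagents that add atoms: none
Why: Benzylic dehydrogenation: hydride abstraction at C7, activated by the ortho and para methoxy groups, then loss of H-6; the quaternary C10 prevents aromatisation.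

Step 15
Reactants: 22 11,12,14-trimethoxyabieta-6,8,11,13-tetraen-19,20-olide
Product: 24 12-hydroxy-11,14-dioxoabieta-6,8,12-trien-19,20-olide, via triol 23 (not isolated)
Conditions: BBr3, CH2Cl2, −78 to 0 °C; then H2O, EtOAc, air (O2), rt
Reagents that add atoms: none
Why: Lewis acid cleavage of the three aryl methyl ethers gives a 1,2,4-trihydroxyarene that should autoxidise in air to the 2-hydroxy-1,4-quinone.

Step 16
Reactants: 24 12-hydroxy-11,14-dioxoabieta-6,8,12-trien-19,20-olide
Product: 25 12-acetoxy-11,14-dioxoabieta-6,8,12-trien-19,20-olide (target)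
Conditions: Ac2O, pyridine, DMAP (cat.), CH2Cl2, 0 °C
Reagents that add atoms: acetic anhydride, CC(=O)OC(C)=O
Why: O-Acylation of the acidic hydroxyquinone OH.

Compound list

1 | 1,2,4-trimethoxybenzene | COc1ccc(OC)c(OC)c1 | starting material
2 | 2-(2,3,6-trimethoxyphenyl)propan-2-ol | COc1ccc(OC)c(OC)c1C(C)(C)O | intermediate
3 | 1,2,4-trimethoxy-3-(propan-2-yl)benzene | COc1ccc(OC)c(OC)c1C(C)C | intermediate
4 | succinic anhydride | O=C1CCC(=O)O1 | starting material
5 | 4-oxo-4-[2,4,5-trimethoxy-3-(propan-2-yl)phenyl]butanoic acid | COc1c(C(=O)CCC(O)=O)cc(OC)c(OC)c1C(C)C | intermediate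
6 | 4-[2,4,5-trimethoxy-3-(propan-2-yl)phenyl]butanoic acid | COc1c(CCCC(O)=O)cc(OC)c(OC)c1C(C)C | intermediate
7 | 5,7,8-trimethoxy-6-(propan-2-yl)-3,4-dihydronaphthalen-1(2H)-one | COc1c2CCCC(=O)c2c(OC)c(OC)c1C(C)C | intermediate
8 | 5,7,8-trimethoxy-6-(propan-2-yl)-3,4-dihydronaphthalen-1-yl trifluoromethanesulfonate | COc1c2CCC=C(OS(=O)(=O)C(F)(F)F)c2c(OC)c(OC)c1C(C)C | intermediate
9 | tert-butyl pent-4-enoate | C=CCCC(=O)OC(C)(C)C | starting material
10 | tert-butyl 2-formylpent-4-enoate (racemic, largely enolised) | C=CCC(C=O)C(=O)OC(C)(C)C | intermediate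
11 | (−)-menthone, (2S,5R)-5-methyl-2-(propan-2-yl)cyclohexan-1-one | C[C@@H]1CC[C@H](C(=O)C1)C(C)C | starting material
12 | 5-(prop-2-en-1-yl)-4H-1,3-dioxin-4-one whose C2 is the spiro carbon C1' of the menthane ring (C2' isopropyl and C5' methyl as in 11); spiro epimer with the ring CH2 (C6') on the dioxinone face from which C4(=O)→C5→C6→O1 runs anticlockwise and the isopropyl-bearing C2' on the other face | O=C1C(CC=C)=CO[C@@]2(O1)C[C@H](C)CC[C@H]2C(C)C | intermediate
13 | 9-[3-(dioxinon-5-yl)propyl]-9-borabicyclo[3.3.1]nonane, ketal as in 12 (not isolated) | O=C1C(CCCB3C4CCCC3CCC4)=CO[C@@]2(O1)C[C@H](C)CC[C@H]2C(C)C | intermediate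
14 | analogue of 12 with 3-[5,7,8-trimethoxy-6-(propan-2-yl)-3,4-dihydronaphthalen-1-yl]propyl at C5 of the dioxinone | COc1c2CCC=C(CCCC3=CO[C@@]4(OC3=O)C[C@H](C)CC[C@H]4C(C)C)c2c(OC)c(OC)c1C(C)C | intermediate
15 | crossed photoadduct: cyclobutane C4–C5–C10–C20 within a bicyclo[3.1.1]heptane (ring A bridged by C20); C20 and C4 on the β face of the C5–C10 bond, H-5 α, H-20 syn to the C1–C3 bridge, C19 exo; ketal as in 12 | COc1c(C(C)C)c(OC)c2c(c1OC)[C@]34CCC[C@@]5(C(=O)O[C@]6(O[C@@H]35)C[C@H](C)CC[C@H]6C(C)C)[C@@H]4CC2 | intermediate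
16 | trans-fused aldehyde ester: 10β-CHO, H-5 α, CO2Me on C4 (both C4 epimers; not isolated) | COc1c(C(C)C)c(OC)c2c(c1OC)[C@@]3(C=O)CCCC(C(=O)OC)[C@@H]3CC2 | intermediate
17 | as 16 with 10β-CH(OMe)2 (both C4 epimers) | COc1c(C(C)C)c(OC)c2c(c1OC)[C@@]3(C(OC)OC)CCCC(C(=O)OC)[C@@H]3CC2 | intermediate
18 | methyl 11,12,14,20,20-pentamethoxyabieta-8,11,13-trien-19-oate (4α-Me, 4β-CO2Me, H-5 α, 10β-CH(OMe)2) | COc1c(C(C)C)c(OC)c2c(c1OC)[C@@]3(C(OC)OC)CCC[C@](C)(C(=O)OC)[C@@H]3CC2 | intermediate
19 | methyl 11,12,14-trimethoxy-20-oxoabieta-8,11,13-trien-19-oate (not isolated) | COc1c(C(C)C)c(OC)c2c(c1OC)[C@@]3(C=O)CCC[C@](C)(C(=O)OC)[C@@H]3CC2 | intermediate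
20 | methyl 20-hydroxy-11,12,14-trimethoxyabieta-8,11,13-trien-19-oate (not isolated) | COc1c(C(C)C)c(OC)c2c(c1OC)[C@@]3(CO)CCC[C@](C)(C(=O)OC)[C@@H]3CC2 | intermediate
21 | 11,12,14-trimethoxyabieta-8,11,13-trien-19,20-olide (C19 carbonyl, O on C20; H-5 α) | COc1c(C(C)C)c(OC)c2c(c1OC)[C@]13CCC[C@](C)(C(=O)OC1)[C@@H]3CC2 | intermediate
22 | 11,12,14-trimethoxyabieta-6,8,11,13-tetraen-19,20-olide | COc1c(C(C)C)c(OC)c2c(c1OC)[C@]13CCC[C@](C)(C(=O)OC1)[C@@H]3C=C2 | intermediate
23 | 11,12,14-trihydroxyabieta-6,8,11,13-tetraen-19,20-olide (not isolated) | Oc1c(C(C)C)c(O)c2c(c1O)[C@]13CCC[C@](C)(C(=O)OC1)[C@@H]3C=C2 | intermediate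
24 | 12-hydroxy-11,14-dioxoabieta-6,8,12-trien-19,20-olide | OC1=C(C(C)C)C(=O)C2=C(C1=O)[C@]13CCC[C@](C)(C(=O)OC1)[C@@H]3C=C2 | intermediate
25 | 12-acetoxy-11,14-dioxoabieta-6,8,12-trien-19,20-olide (H-5 α, C20 β, C19 β, C18 α) | CC(=O)OC1=C(C(C)C)C(=O)C2=C(C1=O)[C@]13CCC[C@](C)(C(=O)OC1)[C@@H]3C=C2 | target

Total steps: 16. Longest linear sequence: 14 steps (from 1 through steps 1–6 and 9–16).

Steps most likely to fail

Step 10. The photocycloaddition may close in the straight sense (C4 to C10, C20 to C5), may lose its excitation by energy transfer to the electron-rich styrene chromophore, or the ketal may discriminate the two dioxinone faces poorly. The fallback is a bimolecular de Mayo sequence that still joins C20 to C10 and C4 to C5 in one photochemical operation and closes ring A afterwards. It sets out from 8 and returns at 21.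
- Suzuki–Miyaura coupling of 8 with B-(3-chloropropyl)-9-borabicyclo[3.3.1]nonane F1 (from allyl chloride and 9-BBN) should give 1-(3-chloropropyl)-5,7,8-trimethoxy-6-(propan-2-yl)-3,4-dihydronaphthalene F2.
- tert-Butyl propanoate is formylated as in step 7 to tert-butyl 2-methyl-3-oxopropanoate F3, which is ketalised with 11 as in step 8 to the 5-methyl spiro dioxinone F4. The spiro epimer opposite to 12 is used, because the expected anti adduct presents the other dioxinone face.
- Irradiation of F2 with F4 (Pyrex, MeCN/acetone) should give the head-to-tail cis-anti-cis photoadduct F5.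
- NaOMe in MeOH opens F5 by retro-aldol to the aldehyde ester F6, and NaBH4 in the same flask followed by lactonisation gives the cis-fused δ-lactone F7.
- KN(SiMe3)2 in THF then closes ring A by intramolecular alkylation of the lactone enolate at C3, a bridged closure that can only give the natural C4 configuration, and delivers 21.

Step 15. HBr may add to the electron-rich C6=C7 bond, the hindered methyl ethers may be cleaved incompletely, or the boron halide may open the lactone. The fallback runs from 22 to 24 without a boron halide. Oxidative demethylation with (NH4)2Ce(NO3)6 in MeCN/H2O at 0 °C should give the 12-methoxy-11,14-quinone F8. Acid hydrolysis of its vinylogous ester (aq. HClO4, dioxane, 50 °C) then gives 24.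

Step 14. Hydride abstraction may occur at the isopropyl methine instead of C7, or the styrene formed may be oxidised further. The fallback runs from 21 to 22 by a radical halogenation–elimination sequence. Benzylic bromination (N-bromosuccinimide, dibenzoyl peroxide cat., PhCF3, 80 °C; the arene has no free ring position) should give the 7-bromide F9. E2 elimination with DBU in toluene then gives 22.

Further compounds

F1 | step 10 | B-(3-chloropropyl)-9-borabicyclo[3.3.1]nonane | ClCCCB1C2CCCC1CCC2
F2 | step 10 | 1-(3-chloropropyl)-5,7,8-trimethoxy-6-(propan-2-yl)-3,4-dihydronaphthalene | COc1c2CCC=C(CCCCl)c2c(OC)c(OC)c1C(C)C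
F3 | step 10 | tert-butyl 2-methyl-3-oxopropanoate (racemic, largely enolised) | CC(C=O)C(=O)OC(C)(C)C
F4 | step 10 | spiro ketal of 5-methyl-4H-1,3-dioxin-4-one with (−)-menthone, spiro epimer opposite to 12 | O=C1C(C)=CO[C@]2(O1)C[C@H](C)CC[C@H]2C(C)C
F5 | step 10 | head-to-tail cis-anti-cis photoadduct (cyclobutane C4–C5–C10–C20; C20 and C4 β on ring B, H-5 α, dioxanone anti to ring B) | COc1c(C(C)C)c(OC)c2c(c1OC)[C@]3(CCCCl)[C@H]4O[C@@]5(C[C@H](C)CC[C@H]5C(C)C)OC(=O)[C@@]4(C)[C@@H]3CC2
F6 | step 10 | aldehyde ester: 10β-CHO, 10-(3-chloropropyl), H-5 α, C5 bearing CH(CH3)CO2Me (both C4 epimers) | COc1c(C(C)C)c(OC)c2c(c1OC)[C@@](C=O)(CCCCl)[C@H](C(C)C(=O)OC)CC2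
F7 | step 10 | cis-fused δ-lactone (C19 carbonyl, O on C20) with 3-chloropropyl on C10 (both C4 epimers) | COc1c(C(C)C)c(OC)c2c(c1OC)[C@]3(CCCCl)COC(=O)C(C)[C@@H]3CC2
F8 | step 15 | 12-methoxy-11,14-dioxoabieta-6,8,12-trien-19,20-olide | COC1=C(C(C)C)C(=O)C2=C(C1=O)[C@]13CCC[C@](C)(C(=O)OC1)[C@@H]3C=C2
F9 | step 14 | 7-bromo-11,12,14-trimethoxyabieta-8,11,13-trien-19,20-olide (C7 epimers) | COc1c(C(C)C)c(OC)c2c(c1OC)[C@]13CCC[C@](C)(C(=O)OC1)[C@@H]3CC2Br
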